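Take the dusk run: its 1.05 M of reagent stood against 1.5 M of starting material, so reagent is the limiting reagent if each product takes one of each.

| flask | starting material | reagent | scavenger | free catalyst | remark |
|---|---|---|---|---|---|
| dusk | 1.5 M | 1.05 M | 1.2 M | 8.2 mM | run made earlier |
| spring | 1.5 M | 1.05 M | 1.8 M | 16 mM | run made earlier |
| flask | 1.5 M | 1.05 M | 1.80 M | 8.2 mM |  |

| run | time / h | product / % |
|---|---|---|
| dusk | 0.667 | 1 |
| dusk | 1.33 | 6 |
| dusk | 3.00 | 6 |
| dusk | 8.00 | 14 |
| spring | 0.667 | 1 |
| spring | 1.33 | 5 |
| spring | 3.00 | 11 |
| spring | 8.00 | 18 |

(standard deviation of a reading: 2 percentage points)

1. apparent order in free catalyst when 20 % of the starting material are converted (percent change of the rate of making product for one percent more free catalyst charged)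
2. apparent order in reagent when 20 % of the starting material are converted (percent change of the rate of making product for one percent more reagent charged)

- no earlier run changes the charge of reagent; that part of a forecast is a guess

Spring carried twice the free catalyst of dusk and also more scavenger than dusk, so these readings don't part the two. Neither run changed the reagent.

Keep the ledger for the flask, assuming one reagent per product:

charged: c(reagent) = 1.05 M

spent at 20 % conversion: 0.300 M

left: c(reagent) = 0.750 M

Now add one percent to the charge. Hold the conversion, and the spent entry stays put, so the whole addition lands on the last line. That gives the leverage:

L = c(reagent) charged / c(reagent) left = 1.40, the percent rise of reagent left for one percent more charged.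

If the rate feels reagent through what is left, the apparent order is L times the order in reagent left. Taking that order to lie between zero and one, an assumption the runs can't test, my range runs from zero to 1.40, and I commit to its middle, 0.700.

The forecast stands higher, at 0.9 (0.1 to 1.8) for reagent, with 0.6 (0.2 to 1.1) for free catalyst. It warns: “Reagent was never varied, so ord_B is a guess”.

The flask gives 0.77 for reagent and 0.83 for free catalyst.

    reagent + catalyst intermediate A → catalyst intermediate B (k = 4.70 /M/h)
    2 catalyst intermediate B ⇌ resting dimer, settled at all times (K = 880 /M)
    scavenger + released group → scavenged by-product (k = 1.50 /M/h)
    reagent + released group ⇌ idle adduct, settled at all times (K = 1.80 /M)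
    catalyst intermediate B → released group + catalyst intermediate C (k = 20.0 /h)
    catalyst intermediate C → free catalyst + product (k = 2200 /h)
    starting material + free catalyst → catalyst intermediate A (k = 150 /M/h)

At 10.0 h the flask has lost 0.230 M of reagent and 0.222 M of starting material, a ratio of 1.03 where the ledger assumes one. The fit of a single step, first order in starting material, reagent and free catalyst, gives 1.40, which is L times one. Divide the flask's own order by L: on the ledger's reckoning, the order in reagent left is 0.550.

(The readings were computed for substances that don't exist, noise included.)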